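**Plan**
Retrosynthetic cuts, in order: the three O–Si bonds and the 4'-O–CH2 bond of the prenyl ether, the aryl ketone bond C4–C4a of ring C, the benzylic ether bond C2–O1, and finally C2–C3.
Forward: ring A (phloroglucinol) and ring B (3,4-dihydroxybenzaldehyde) are bought. The ring B aldehyde is homologated to a β-keto ester (C2–C3), reduced and joined to ring A through O1. Ring C is the only ring made, and it is closed last by acylation at C4a.
Enabling feature: in the 3,5-disilyloxyphenyl ether the two ring A carbons ortho to O1 (future C4a and C8) are equivalent by symmetry. Each lies ortho to one silyloxy group and para to the other, so C4–C4a closure can give only the 5,7-dioxygenated chroman-4-one.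
Stereochemistry: C2 is the only stereocentre. Asymmetric transfer hydrogenation sets (R), the Mitsunobu etherification inverts it to (S), and all later steps avoid bases that could open ring C.
Ring B carries an allyl carbonate on O4' and a silyl ether on O3'. The carbonate keeps ring B electron-poor, so C2–O1 resists ionisation in acid, and zerovalent palladium removes it under neutral conditions. The acid-labile prenyl group is attached only after the acylation.

Key step: step 9

Remark: flavanone numbering (O1, C2, C3, C4, C4a, C5–C8, C8a, primed positions for ring B) is also used for the open-chain precursors. TBS = tert-butyldimethylsilyl. tert-Butyl diazoacetate, allyl chloroformate and prenol are taken as commercial.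

Step 1
Reactants: 1 3,4-dihydroxybenzaldehyde
Product: 2 3,4-bis(tert-butyldimethylsilyloxy)benzaldehyde
Conditions: TBSCl (2.4 equiv), imidazole (5 equiv), DMF, 0 °C to rt
Reagents that add atoms: tert-butyldimethylsilyl chloride, CC(C)(C)[Si](C)(C)Cl
Why: Imidazole-promoted O-silylation of both phenols gives two silyl ethers that differ only in their electronic link to the formyl group, and step 2 exploits that difference.

Step 2
Reactants: 2 3,4-bis(tert-butyldimethylsilyloxy)benzaldehyde
Product: 3 3-(tert-butyldimethylsilyloxy)-4-hydroxybenzaldehyde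
Conditions: LiOAc (0.1 equiv), DMF–H2O (50:1), rt
Reagents that add atoms: none
Why: Acetate-catalysed hydrolysis of aryl silyl ethers is fastest where the departing phenoxide is best stabilised, so at room temperature only the O4–Si bond para to the formyl group should break, and any silyl shuttling between the catechol oxygens ends on O3 because negative charge is best held on O4.

Step 3
Reactants: 3 3-(tert-butyldimethylsilyloxy)-4-hydroxybenzaldehyde
Product: 4 4-(allyloxycarbonyloxy)-3-(tert-butyldimethylsilyloxy)benzaldehyde
Conditions: allyl chloroformate (1.2 equiv), pyridine (2 equiv), CH2Cl2, 0 °C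
Reagents that add atoms: allyl chloroformate, C=CCOC(=O)Cl
Why: Carbonate formation (O-acylation with a chloroformate) occurs at the only free phenol, and adding the acyl-type group after the silyl group avoids the O4-to-O3 acyl shift and the cyclic carbonate formation that a free neighbouring 3-OH would allow.

Step 4
Reactants: 4 4-(allyloxycarbonyloxy)-3-(tert-butyldimethylsilyloxy)benzaldehyde, 5 tert-butyl diazoacetate
Product: 6 tert-butyl 3-[4-(allyloxycarbonyloxy)-3-(tert-butyldimethylsilyloxy)phenyl]-3-oxopropanoate
Conditions: SnCl2 (0.1 equiv), CH2Cl2, rt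
Reagents that add atoms: none
Why: In the Roskamp reaction the diazo carbon adds to the SnCl2-activated aldehyde (C2–C3 bond) and loss of N2 with a 1,2-hydride shift gives the β-keto ester, the electron-poor aryl group disfavouring the competing aryl shift.

Step 5
Reactants: 6 tert-butyl 3-[4-(allyloxycarbonyloxy)-3-(tert-butyldimethylsilyloxy)phenyl]-3-oxopropanoate
Product: 7 tert-butyl (R)-3-[4-(allyloxycarbonyloxy)-3-(tert-butyldimethylsilyloxy)phenyl]-3-hydroxypropanoate
Conditions: RuCl[(R,R)-TsDPEN](p-cymene) (1 mol %), HCO2H–Et3N (5:2), EtOAc, rt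
Reagents that add atoms: none
Why: In the Noyori asymmetric transfer hydrogenation the (R,R)-TsDPEN ruthenium hydride reduces the aryl ketone through the outer-sphere six-membered transition state, with the aryl group held against the cymene ligand, which is the sense that turns acetophenone into (R)-1-phenylethanol, so the (R)-carbinol should form while alkene, carbonate, ester and silyl ether stay untouched.

Step 6
Reactants: 8 phloroglucinol
Product: 9 3,5-bis(tert-butyldimethylsilyloxy)phenol
Conditions: TBSCl (2.0 equiv), imidazole (4 equiv), DMF, 0 °C to rt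
Reagents that add atoms: tert-butyldimethylsilyl chloride, CC(C)(C)[Si](C)(C)Cl
Why: This is a statistical O-silylation of a threefold symmetric triphenol, the disilyl ether being separated by chromatography from the mono- and trisilyl ethers, which can be recycled.

Step 7
Reactants: 7 tert-butyl (R)-3-[4-(allyloxycarbonyloxy)-3-(tert-butyldimethylsilyloxy)phenyl]-3-hydroxypropanoate, 9 3,5-bis(tert-butyldimethylsilyloxy)phenol
Product: 10 tert-butyl (S)-3-[4-(allyloxycarbonyloxy)-3-(tert-butyldimethylsilyloxy)phenyl]-3-[3,5-bis(tert-butyldimethylsilyloxy)phenoxy]propanoate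
Conditions: PPh3 (1.5 equiv), DIAD (1.5 equiv), toluene, 0 °C to rt
Reagents that add atoms: none
Why: In the Mitsunobu etherification the phenoxide of 9 displaces the alkoxyphosphonium ion of the (R)-carbinol by SN2 with inversion to give (S) at C2, and the carbonate para to the reacting carbon suppresses the SN1 leakage that lowers the enantiomeric purity of electron-rich benzylic alcohols.

Step 8
Reactants: 10 tert-butyl (S)-3-[4-(allyloxycarbonyloxy)-3-(tert-butyldimethylsilyloxy)phenyl]-3-[3,5-bis(tert-butyldimethylsilyloxy)phenoxy]propanoate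
Product: 12 (S)-3-[4-(allyloxycarbonyloxy)-3-(tert-butyldimethylsilyloxy)phenyl]-3-[3,5-bis(tert-butyldimethylsilyloxy)phenoxy]propanoic acid, via trimethylsilyl ester 11 (not isolated)
Conditions: TMSOTf (3 equiv), 2,6-lutidine (4 equiv), CH2Cl2, 0 °C to rt; then pH 4 aqueous buffer
Reagents that add atoms: none
Why: In this silyl triflate-mediated tert-butyl ester cleavage, silylation of the ester carbonyl and loss of isobutene under lutidine buffering give the silyl ester, which hydrolyses on work-up, so no base is present that could expel the aryloxide by E1cB and no tert-butyl cation persists in acid to alkylate the very nucleophilic ring A.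

Step 9
Reactants: 12 (S)-3-[4-(allyloxycarbonyloxy)-3-(tert-butyldimethylsilyloxy)phenyl]-3-[3,5-bis(tert-butyldimethylsilyloxy)phenoxy]propanoic acid
Product: 14 (2S)-4'-O-(allyloxycarbonyl)-3',5,7-tris-O-(tert-butyldimethylsilyl)eriodictyol, via acyl trifluoroacetate 13 (not isolated)
Conditions: (CF3CO)2O (1.5 equiv), CH2Cl2, 0 °C to rt
Reagents that add atoms: none
Why: The acid exchanges with the anhydride to give acyl trifluoroacetate 13, which, helped by the trifluoroacetic acid released, behaves as an acylium equivalent; a ring A carbon ortho to O1 attacks it and the arenium ion loses its proton, forming C4–C4a. The closest known reaction type is the intramolecular Friedel–Crafts acylation of 3-aryloxypropanoic acids to chroman-4-ones. Ring C closes as a six-membered ring in a 6-exo-trig manner at the anhydride carbonyl (the C=O bond stays outside the new ring), with the arene carbon as the nucleophilic terminus of the O1–C2–C3 tether. No stereocentre is created, and C2 should keep its (S) configuration because none of its bonds takes part; ionisation of C2–O1 is held back by the electron-withdrawing carbonate para to C2 on ring B, by the low temperature and by the absence of a strong Lewis acid, which the electron-rich ring A makes unnecessary. Regioselectivity is built into the substrate, since the two carbons ortho to O1 are symmetry-equivalent and doubly activated, while the carbon between the two silyloxy groups is out of reach of the three-atom tether. Chemoselectivity rests on trifluoroacetate being the better leaving group (alkanoyl rather than trifluoroacetyl transfer), on the small excess of anhydride, on the deactivated ring B, and on the new ketone deactivating ring A against a second acylation.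

Step 10
Reactants: 14 (2S)-4'-O-(allyloxycarbonyl)-3',5,7-tris-O-(tert-butyldimethylsilyl)eriodictyol
Product: 15 (2S)-3',5,7-tris-O-(tert-butyldimethylsilyl)eriodictyol
Conditions: Pd(PPh3)4 (5 mol %), dimedone (3 equiv), THF, rt
Reagents that add atoms: none
Why: In this Tsuji–Trost-type deallylation zerovalent palladium ionises the allyl carbonate, CO2 is lost and dimedone traps the π-allyl unit while its acidity protonates the phenoxide at once, so the solvolysis-prone 7-O-silyl ether para to the ketone, the C2 centre and the position of the 3'-O-silyl group should all be left alone.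

Step 11
Reactants: 15 (2S)-3',5,7-tris-O-(tert-butyldimethylsilyl)eriodictyol, 16 prenol (3-methylbut-2-en-1-ol)
Product: 17 (2S)-3',5,7-tris-O-(tert-butyldimethylsilyl)-4'-O-prenyleriodictyol
Conditions: PPh3 (1.3 equiv), DIAD (1.3 equiv), THF, 0 °C
Reagents that add atoms: none
Why: The Mitsunobu etherification of the single free phenol with a primary allylic alcohol (SN2 at the CH2 of activated prenol) runs under nearly neutral conditions and avoids the carbonate bases that would open ring C by retro-oxa-Michael reaction and racemise C2.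

Step 12
Reactants: 17 (2S)-3',5,7-tris-O-(tert-butyldimethylsilyl)-4'-O-prenyleriodictyol
Product: 18 monotesone A, (2S)-5,7-dihydroxy-2-[3-hydroxy-4-(3-methylbut-2-enyloxy)phenyl]chroman-4-one
Conditions: Bu4NF (3.5 equiv), AcOH (4 equiv), THF, 0 °C
Reagents that add atoms: none
Why: The fluoride-induced cleavage of the three aryl silyl ethers is buffered with acetic acid, so each phenoxide is protonated as it forms and the flavanone–chalcone equilibrium that would racemise C2 is not entered, while the prenyl ether is inert to fluoride.

**Compound list**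
1 | 3,4-dihydroxybenzaldehyde | O=Cc1ccc(O)c(O)c1 | starting material
2 | 3,4-bis(tert-butyldimethylsilyloxy)benzaldehyde | O=Cc1ccc(O[Si](C)(C)C(C)(C)C)c(O[Si](C)(C)C(C)(C)C)c1 | intermediate
3 | 3-(tert-butyldimethylsilyloxy)-4-hydroxybenzaldehyde | O=Cc1ccc(O)c(O[Si](C)(C)C(C)(C)C)c1 | intermediate
4 | 4-(allyloxycarbonyloxy)-3-(tert-butyldimethylsilyloxy)benzaldehyde | C=CCOC(=O)Oc1ccc(C=O)cc1O[Si](C)(C)C(C)(C)C | intermediate
5 | tert-butyl diazoacetate | CC(C)(C)OC(=O)C=[N+]=[N-] | starting material
6 | tert-butyl 3-[4-(allyloxycarbonyloxy)-3-(tert-butyldimethylsilyloxy)phenyl]-3-oxopropanoate | C=CCOC(=O)Oc1ccc(C(=O)CC(=O)OC(C)(C)C)cc1O[Si](C)(C)C(C)(C)C | intermediate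
7 | tert-butyl (R)-3-[4-(allyloxycarbonyloxy)-3-(tert-butyldimethylsilyloxy)phenyl]-3-hydroxypropanoate | C=CCOC(=O)Oc1ccc([C@H](O)CC(=O)OC(C)(C)C)cc1O[Si](C)(C)C(C)(C)C | intermediate
8 | phloroglucinol | Oc1cc(O)cc(O)c1 | starting material
9 | 3,5-bis(tert-butyldimethylsilyloxy)phenol | Oc1cc(O[Si](C)(C)C(C)(C)C)cc(O[Si](C)(C)C(C)(C)C)c1 | intermediate
10 | tert-butyl (S)-3-[4-(allyloxycarbonyloxy)-3-(tert-butyldimethylsilyloxy)phenyl]-3-[3,5-bis(tert-butyldimethylsilyloxy)phenoxy]propanoate | C=CCOC(=O)Oc1ccc([C@@H](Oc2cc(O[Si](C)(C)C(C)(C)C)cc(O[Si](C)(C)C(C)(C)C)c2)CC(=O)OC(C)(C)C)cc1O[Si](C)(C)C(C)(C)C | intermediate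
11 | trimethylsilyl (S)-3-[4-(allyloxycarbonyloxy)-3-(tert-butyldimethylsilyloxy)phenyl]-3-[3,5-bis(tert-butyldimethylsilyloxy)phenoxy]propanoate (not isolated) | C=CCOC(=O)Oc1ccc([C@@H](Oc2cc(O[Si](C)(C)C(C)(C)C)cc(O[Si](C)(C)C(C)(C)C)c2)CC(=O)O[Si](C)(C)C)cc1O[Si](C)(C)C(C)(C)C | intermediate
12 | (S)-3-[4-(allyloxycarbonyloxy)-3-(tert-butyldimethylsilyloxy)phenyl]-3-[3,5-bis(tert-butyldimethylsilyloxy)phenoxy]propanoic acid | C=CCOC(=O)Oc1ccc([C@@H](Oc2cc(O[Si](C)(C)C(C)(C)C)cc(O[Si](C)(C)C(C)(C)C)c2)CC(=O)O)cc1O[Si](C)(C)C(C)(C)C | intermediate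
13 | mixed anhydride of acid 12 and trifluoroacetic acid (not isolated) | C=CCOC(=O)Oc1ccc([C@@H](Oc2cc(O[Si](C)(C)C(C)(C)C)cc(O[Si](C)(C)C(C)(C)C)c2)CC(=O)OC(=O)C(F)(F)F)cc1O[Si](C)(C)C(C)(C)C | intermediate
14 | (2S)-4'-O-(allyloxycarbonyl)-3',5,7-tris-O-(tert-butyldimethylsilyl)eriodictyol | C=CCOC(=O)Oc1ccc([C@@H]2CC(=O)c3c(O[Si](C)(C)C(C)(C)C)cc(O[Si](C)(C)C(C)(C)C)cc3O2)cc1O[Si](C)(C)C(C)(C)C | intermediate
15 | (2S)-3',5,7-tris-O-(tert-butyldimethylsilyl)eriodictyol | Oc1ccc([C@@H]2CC(=O)c3c(O[Si](C)(C)C(C)(C)C)cc(O[Si](C)(C)C(C)(C)C)cc3O2)cc1O[Si](C)(C)C(C)(C)C | intermediate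
16 | prenol (3-methylbut-2-en-1-ol) | CC(C)=CCO | starting material
17 | (2S)-3',5,7-tris-O-(tert-butyldimethylsilyl)-4'-O-prenyleriodictyol | CC(C)=CCOc1ccc([C@@H]2CC(=O)c3c(O[Si](C)(C)C(C)(C)C)cc(O[Si](C)(C)C(C)(C)C)cc3O2)cc1O[Si](C)(C)C(C)(C)C | intermediate
18 | monotesone A | CC(C)=CCOc1ccc([C@@H]2CC(=O)c3c(O)cc(O)cc3O2)cc1O | target

Total step count: 12. Longest linear sequence: 11 steps (steps 1–5 and 7–12, from 3,4-dihydroxybenzaldehyde).

**Steps most likely to fail**

Step 9. The trifluoroacetic acid released may ionise the C2–O1 bond, or cause elimination and re-addition of the aryloxide, which would erode configurational purity. It may also strip silyl groups from ring A, and the excess anhydride may trifluoroacetylate ring A intermolecularly. The fallback gives up the one-pot Brønsted-acidic activation for a discrete acyl halide that is ionised by a Lewis acid in the cold. It sets out from 12. Treatment with 1-chloro-N,N,2-trimethylprop-1-en-1-amine in CH2Cl2 at 0 °C should give, under neutral conditions, (S)-3-[4-(allyloxycarbonyloxy)-3-(tert-butyldimethylsilyloxy)phenyl]-3-[3,5-bis(tert-butyldimethylsilyloxy)phenoxy]propanoyl chloride F1. SnCl4 in CH2Cl2 at −78 °C then closes the same C4–C4a bond at a temperature where ether ionisation and desilylation are frozen out. The fallback comes back to the route at 14.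

Step 7. The activated carbinol may undergo β-elimination to the cinnamate, driven by the acidic hydrogens next to the ester, and part of the substitution may run through a benzylic cation with loss of enantiomeric purity. The fallback replaces phosphonium activation of the alcohol by alkyl–oxygen opening of a β-lactone. It sets out from 7.
- Acidolysis (CF3CO2H, CH2Cl2, 0 °C to rt; ring A is not yet present) gives (R)-3-[4-(allyloxycarbonyloxy)-3-(tert-butyldimethylsilyloxy)phenyl]-3-hydroxypropanoic acid F2.
- Carboxyl activation with benzenesulfonyl chloride in pyridine at 0 °C lactonises F2 with retention to (R)-4-[4-(allyloxycarbonyloxy)-3-(tert-butyldimethylsilyloxy)phenyl]oxetan-2-one F3.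
- Phenol 9 is converted with NaH in THF at 0 °C into sodium 3,5-bis(tert-butyldimethylsilyloxy)phenoxide F4. F4 attacks the benzylic ring carbon of F3 by SN2 with inversion, as phenoxides do with β-butyrolactone, to give sodium (S)-3-[4-(allyloxycarbonyloxy)-3-(tert-butyldimethylsilyloxy)phenyl]-3-[3,5-bis(tert-butyldimethylsilyloxy)phenoxy]propanoate F5.
- Acidification comes back to the route at 12, so step 8 is bypassed as well.

Step 11. While the 4'-phenol is deprotonated in the Mitsunobu medium, the neighbouring 3'-O-silyl group may migrate to the 4'-oxygen and scramble the positions of prenyl and hydroxyl on ring B. Some SN2' attack on activated prenol is also possible. The fallback never liberates the phenol and builds the prenyl group on the oxygen from the carbonate that is already there. It sets out from 14. Pd(PPh3)4 (5 mol %) in THF without any allyl scavenger should bring about decarboxylative O-allylation within the ion pair, giving (2S)-4'-O-allyl-3',5,7-tris-O-(tert-butyldimethylsilyl)eriodictyol F6. Cross-metathesis of F6 with excess 2-methyl-2-butene (second-generation Grubbs catalyst, 5 mol %, CH2Cl2, 40 °C) converts the allyl ether into the prenyl ether. The fallback comes back to the route at 17, so step 10 is bypassed as well.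

**Further compounds**
F1 | step 9 | (S)-3-[4-(allyloxycarbonyloxy)-3-(tert-butyldimethylsilyloxy)phenyl]-3-[3,5-bis(tert-butyldimethylsilyloxy)phenoxy]propanoyl chloride | C=CCOC(=O)Oc1ccc([C@@H](Oc2cc(O[Si](C)(C)C(C)(C)C)cc(O[Si](C)(C)C(C)(C)C)c2)CC(=O)Cl)cc1O[Si](C)(C)C(C)(C)C
F2 | step 7 | (R)-3-[4-(allyloxycarbonyloxy)-3-(tert-butyldimethylsilyloxy)phenyl]-3-hydroxypropanoic acid | C=CCOC(=O)Oc1ccc([C@H](O)CC(=O)O)cc1O[Si](C)(C)C(C)(C)C
F3 | step 7 | (R)-4-[4-(allyloxycarbonyloxy)-3-(tert-butyldimethylsilyloxy)phenyl]oxetan-2-one | C=CCOC(=O)Oc1ccc([C@H]2CC(=O)O2)cc1O[Si](C)(C)C(C)(C)C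
F4 | step 7 | sodium 3,5-bis(tert-butyldimethylsilyloxy)phenoxide | [Na+].[O-]c1cc(O[Si](C)(C)C(C)(C)C)cc(O[Si](C)(C)C(C)(C)C)c1
F5 | step 7 | sodium (S)-3-[4-(allyloxycarbonyloxy)-3-(tert-butyldimethylsilyloxy)phenyl]-3-[3,5-bis(tert-butyldimethylsilyloxy)phenoxy]propanoate | C=CCOC(=O)Oc1ccc([C@@H](Oc2cc(O[Si](C)(C)C(C)(C)C)cc(O[Si](C)(C)C(C)(C)C)c2)CC(=O)[O-])cc1O[Si](C)(C)C(C)(C)C.[Na+]
F6 | step 11 | (2S)-4'-O-allyl-3',5,7-tris-O-(tert-butyldimethylsilyl)eriodictyol | C=CCOc1ccc([C@@H]2CC(=O)c3c(O[Si](C)(C)C(C)(C)C)cc(O[Si](C)(C)C(C)(C)C)cc3O2)cc1O[Si](C)(C)C(C)(C)C
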